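**Plan**
1. Retrosynthesis: the five O–benzyl bonds are cut last. The benzo ring is then taken back to a cyclohexenone (the C5=C6 unsaturation is removed), so that O1 and the 4-OH become the two oxygens of a 5-substituted cyclohexane-1,3-dione.
2. The O1–C2 bond is cut and C2 is joined to C3a: the dihydrofuran (O1, C2, C3, C3a, C7a) becomes the cyclopropane (C2, C3, C3a) of a spiro[2.5]octane-4,8-dione. Its C3–C3a and C2–C3 bonds go back to an alkylidene dione and a benzylic sulfonium ylide, and the exocyclic C3a=C2 bond to dione plus aldehyde.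
3. Forward order: cyclohexanedione ring (Michael/Claisen), Knoevenagel, spirocyclopropane, growth of the three-membered ring to the dihydrofuran, aromatisation of the six-membered ring, debenzylation.
4. Enabling feature: C2 carries an ortho/para-dioxygenated aryl ring (strong cation stabiliser) and C3 a meta-dioxygenated one. C3a lies between the two oxygenated carbons C4 and C7a of ring A, so it is the central carbon of a masked 1,3-dione; only the spiro bond to C2 ionises, and either carbonyl oxygen can close the ring.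
5. Stereochemistry: C3 comes from a chiral sulfonium ylide (reagent control) and is not touched afterwards; C2 is set trans to C3 in the ring expansion (substrate and thermodynamic control).

Key step: step 7

Assumption: the ylide from the (1R,4R,5R) sulfide 13 is taken to give the required configuration at the carbon that becomes C3; if the sense of induction is the opposite one, the (1S,4S,5S) sulfide is used in the same way.
Remark: 11 is racemic (axial chirality of a 4-substituted alkylidenecyclohexane) and 16, 17 and 18 are mixtures of two epimers at the ring carbon that carries the side chain; this element disappears when that ring becomes aromatic in step 8.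

Step 1
Reactants: 1 1-(benzyloxy)-4-iodobenzene; 2 prop-2-en-1-ol
Product: 3 3-[4-(benzyloxy)phenyl]propanal
Conditions: Pd(OAc)2 (cat.), Bu4NCl, NaHCO3, DMF, 40 °C
Reagents that add atoms: none
Why: Heck arylation of allyl alcohol under phase-transfer conditions, in which β-hydride elimination towards the carbinol carbon and tautomerisation should give the 3-arylpropanal; no stereocentre is formed.

Step 2
Reactants: 3 3-[4-(benzyloxy)phenyl]propanal; 4 1-(triphenyl-λ5-phosphanylidene)propan-2-one
Product: 5 (E)-6-[4-(benzyloxy)phenyl]hex-3-en-2-one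
Conditions: CH2Cl2, 40 °C
Reagents that add atoms: none
Why: Wittig olefination with a stabilised ylide should give the (E)-enone.

Step 3
Reactants: 5 (E)-6-[4-(benzyloxy)phenyl]hex-3-en-2-one; 6 diethyl propanedioate
Product: 9 5-{2-[4-(benzyloxy)phenyl]ethyl}cyclohexane-1,3-dione, via keto ester 7 (not isolated), via keto acid 8 (not isolated)
Conditions: NaOEt, EtOH, reflux; aq. NaOH, reflux; then HCl, 70 °C
Reagents that add atoms: none
Why: Michael addition of malonate to the enone, Claisen (Dieckmann-type) ring closure, saponification and decarboxylation is the classical entry to 5-substituted cyclohexane-1,3-diones; 9 has a mirror plane and no stereocentre.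

Step 4
Reactants: 9 5-{2-[4-(benzyloxy)phenyl]ethyl}cyclohexane-1,3-dione; 10 2,4-bis(benzyloxy)benzaldehyde
Product: 11 2-{[2,4-bis(benzyloxy)phenyl]methylidene}-5-{2-[4-(benzyloxy)phenyl]ethyl}cyclohexane-1,3-dione
Conditions: 10 (1.3 equiv), piperidine/AcOH (cat.), 4 Å MS, CH2Cl2, 0 °C to rt
Reagents that add atoms: none
Why: Knoevenagel condensation, in which the ortho/para-dialkoxy ring should make the product a push–pull alkene that resists a second conjugate addition of 9, helped by excess aldehyde and removal of water.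

Step 5
Reactants: 12 1-(bromomethyl)-3,5-bis(benzyloxy)benzene; 13 (1R,4R,5R)-4,7,7-trimethyl-6-thiabicyclo[3.2.1]octane
Product: 14 (1R,4R,5R)-6-{[3,5-bis(benzyloxy)phenyl]methyl}-4,7,7-trimethyl-6-thiabicyclo[3.2.1]octan-6-ium trifluoromethanesulfonate (one diastereomer at sulfur, as formed)
Conditions: LiOTf, CH2Cl2/H2O, rt
Reagents that add atoms: lithium trifluoromethanesulfonate, [Li+].[O-]S(=O)(=O)C(F)(F)F
Why: SN2 S-alkylation on the exposed lone pair of the bicyclic sulfide with exchange of bromide for the non-nucleophilic triflate should give a single sulfonium diastereomer.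

Step 6
Reactants: 14 sulfonium triflate; 11 alkylidene dione
Product: 16 (1S,2S)-1-[2,4-bis(benzyloxy)phenyl]-2-[3,5-bis(benzyloxy)phenyl]-6-{2-[4-(benzyloxy)phenyl]ethyl}spiro[2.5]octane-4,8-dione, via sulfonium ylide 15 (not isolated)
Conditions: LiHMDS, THF, −78 °C; then 11, −78 to −40 °C; pH 7 work-up, neutral alumina
Reagents that add atoms: none
Why: Proposed new method: the semi-stabilised benzylide 15, held in one conformation with one face shielded by the bicyclic sulfide, should add to the exocyclic carbon of the push–pull alkene 11, and the 1,3-dione enolate so formed should displace the sulfide from the benzylic carbon by 3-exo-tet C-alkylation with inversion, so that the configuration of the carbon bearing the 3,5-dioxygenated ring is fixed by the reagent whatever the configuration of the other ring carbon; the closest known reaction types are the Corey–Chaykovsky-type cyclopropanation of arylidene 1,3-dicarbonyl compounds with benzylic sulfonium ylides, the enantioselective epoxidation and aziridination with sulfonium salts of this sulfide, and the spirocyclopropanation of cyclohexane-1,3-diones through benzylic sulfonium intermediates.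

Step 7
Reactants: 16 spirocyclopropane
Product: 17 (2S,3S)-2-[2,4-bis(benzyloxy)phenyl]-3-[3,5-bis(benzyloxy)phenyl]-6-{2-[4-(benzyloxy)phenyl]ethyl}-3,5,6,7-tetrahydro-1-benzofuran-4(2H)-one
Conditions: Sc(OTf)3 (5 mol %), CH2Cl2, −20 to 0 °C
Reagents that add atoms: none
Why: Sc(III) chelates the 1,3-dione, and the bond between the spiro carbon and the carbon bearing the 2,4-bis(benzyloxy)phenyl group ionises to a metal enolate and a benzylic (quinone-methide-type) cation, which collapses through the enolate oxygen; this is a Cloke–Wilson rearrangement, and the closest precedent is the acid- or iodide-promoted ring expansion of aryl-substituted cyclohexane-1,3-dione-2-spirocyclopropanes to 2-aryl-tetrahydrobenzofuran-4-ones. The dihydrofuran closes in a 5-exo-trig mode, the enol oxygen adding to the exocyclic carbon of the aryl-stabilised cation, so the three-membered ring grows by two atoms (a carbonyl carbon and its oxygen). C3 is the cyclopropane carbon that bears the 3,5-dioxygenated ring; none of its bonds is broken, so it keeps the configuration set in step 6. C2 forms on the face anti to the C3 aryl group, and because the C2–O bond can re-ionise under the same catalyst the trans isomer is also the thermodynamic outcome, whatever the configuration of the cleaved cyclopropane carbon. The step needs cleavage of only one of the two spiro C–C bonds and O- instead of C-capture: the ortho/para-dioxygenated ring stabilises a cation far better than the meta-dioxygenated one, and the vinylogous ester is the thermodynamic sink. A catalytic, aprotic Lewis acid at low temperature is chosen to avoid loss of the proton at C3 from the ion pair.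

Step 8
Reactants: 17 tetrahydrobenzofuranone
Product: 20 (2S,3S)-2-[2,4-bis(benzyloxy)phenyl]-3-[3,5-bis(benzyloxy)phenyl]-6-{2-[4-(benzyloxy)phenyl]ethyl}-2,3-dihydro-1-benzofuran-4-ol, via silyl dienol ether 18 (not isolated), via dienone 19 (not isolated)
Conditions: LDA, TMSCl, THF, −78 °C; then Pd(OAc)2 (1.1 equiv), MeCN, rt
Reagents that add atoms: none
Why: Saegusa–Ito oxidation: kinetic α′-deprotonation of the vinylogous ester at C5 and silylation, then Pd(II)-mediated β-hydride elimination, should give the cross-conjugated dienone, which tautomerises to the phenol; C2 and C3 are not touched.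

Step 9
Reactants: 20 pentabenzyl ether
Product: 21 4-[(2S,3S)-3-(3,5-dihydroxyphenyl)-4-hydroxy-6-[2-(4-hydroxyphenyl)ethyl]-2,3-dihydro-1-benzofuran-2-yl]benzene-1,3-diol
Conditions: H2 (1 atm), 10 % Pd/C, EtOAc/MeOH, rt, stopped at full debenzylation
Reagents that add atoms: none
Why: Hydrogenolysis of the five aryl benzyl ethers under neutral conditions should be faster than cleavage of the hindered cyclic benzylic C2–O bond and leaves both stereocentres unchanged.

**Compound list**
1 | 1-(benzyloxy)-4-iodobenzene | Ic1ccc(OCc2ccccc2)cc1 | starting material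
2 | prop-2-en-1-ol | C=CCO | starting material
3 | 3-[4-(benzyloxy)phenyl]propanal | O=CCCc1ccc(OCc2ccccc2)cc1 | intermediate
4 | 1-(triphenyl-λ5-phosphanylidene)propan-2-one | CC(=O)C=P(c1ccccc1)(c1ccccc1)c1ccccc1 | starting material
5 | (E)-6-[4-(benzyloxy)phenyl]hex-3-en-2-one | CC(=O)/C=C/CCc1ccc(OCc2ccccc2)cc1 | intermediate
6 | diethyl propanedioate | CCOC(=O)CC(=O)OCC | starting material
7 | ethyl 6-{2-[4-(benzyloxy)phenyl]ethyl}-2,4-dioxocyclohexane-1-carboxylate | CCOC(=O)C1C(=O)CC(=O)CC1CCc1ccc(OCc2ccccc2)cc1 | intermediate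
8 | 6-{2-[4-(benzyloxy)phenyl]ethyl}-2,4-dioxocyclohexane-1-carboxylic acid | OC(=O)C1C(=O)CC(=O)CC1CCc1ccc(OCc2ccccc2)cc1 | intermediate
9 | 5-{2-[4-(benzyloxy)phenyl]ethyl}cyclohexane-1,3-dione | O=C1CC(=O)CC(CCc2ccc(OCc3ccccc3)cc2)C1 | intermediate
10 | 2,4-bis(benzyloxy)benzaldehyde | O=Cc1ccc(OCc2ccccc2)cc1OCc1ccccc1 | starting material
11 | 2-{[2,4-bis(benzyloxy)phenyl]methylidene}-5-{2-[4-(benzyloxy)phenyl]ethyl}cyclohexane-1,3-dione | O=C1CC(CCc2ccc(OCc3ccccc3)cc2)CC(=O)C1=Cc1ccc(OCc2ccccc2)cc1OCc1ccccc1 | intermediate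
12 | 1-(bromomethyl)-3,5-bis(benzyloxy)benzene | BrCc1cc(OCc2ccccc2)cc(OCc2ccccc2)c1 | starting material
13 | (1R,4R,5R)-4,7,7-trimethyl-6-thiabicyclo[3.2.1]octane | C[C@@H]1CC[C@@H]2C[C@H]1SC2(C)C | starting material
14 | (1R,4R,5R)-6-{[3,5-bis(benzyloxy)phenyl]methyl}-4,7,7-trimethyl-6-thiabicyclo[3.2.1]octan-6-ium trifluoromethanesulfonate | C[C@@H]1CC[C@@H]2C[C@H]1[S+](Cc1cc(OCc3ccccc3)cc(OCc3ccccc3)c1)C2(C)C.[O-]S(=O)(=O)C(F)(F)F | intermediate
15 | sulfonium benzylide of 14 | C[C@@H]1CC[C@@H]2C[C@H]1[S+]([CH-]c1cc(OCc3ccccc3)cc(OCc3ccccc3)c1)C2(C)C | intermediate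
16 | (1S,2S)-1-[2,4-bis(benzyloxy)phenyl]-2-[3,5-bis(benzyloxy)phenyl]-6-{2-[4-(benzyloxy)phenyl]ethyl}spiro[2.5]octane-4,8-dione | O=C1CC(CCc2ccc(OCc3ccccc3)cc2)CC(=O)C12[C@H](c1ccc(OCc3ccccc3)cc1OCc1ccccc1)[C@H]2c1cc(OCc2ccccc2)cc(OCc2ccccc2)c1 | intermediate
17 | (2S,3S)-2-[2,4-bis(benzyloxy)phenyl]-3-[3,5-bis(benzyloxy)phenyl]-6-{2-[4-(benzyloxy)phenyl]ethyl}-3,5,6,7-tetrahydro-1-benzofuran-4(2H)-one | c1ccccc1COc1ccc(CCC2CC(=O)C3=C(C2)O[C@H](c2ccc(OCc4ccccc4)cc2OCc2ccccc2)[C@H]3c2cc(OCc3ccccc3)cc(OCc3ccccc3)c2)cc1 | intermediate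
18 | 4-O-trimethylsilyl dienol ether of 17 (C4=C5 and C3a=C7a) | c1ccccc1COc1ccc(CCC2C=C(O[Si](C)(C)C)C3=C(C2)O[C@H](c2ccc(OCc4ccccc4)cc2OCc2ccccc2)[C@H]3c2cc(OCc3ccccc3)cc(OCc3ccccc3)c2)cc1 | intermediate
19 | (2S,3S)-2-[2,4-bis(benzyloxy)phenyl]-3-[3,5-bis(benzyloxy)phenyl]-6-{2-[4-(benzyloxy)phenyl]ethyl}-3,7-dihydro-1-benzofuran-4(2H)-one | c1ccccc1COc1ccc(CCC2=CC(=O)C3=C(C2)O[C@H](c2ccc(OCc4ccccc4)cc2OCc2ccccc2)[C@H]3c2cc(OCc3ccccc3)cc(OCc3ccccc3)c2)cc1 | intermediate
20 | (2S,3S)-2-[2,4-bis(benzyloxy)phenyl]-3-[3,5-bis(benzyloxy)phenyl]-6-{2-[4-(benzyloxy)phenyl]ethyl}-2,3-dihydro-1-benzofuran-4-ol | c1ccccc1COc1ccc(CCc2cc(O)c3c(c2)O[C@H](c2ccc(OCc4ccccc4)cc2OCc2ccccc2)[C@H]3c2cc(OCc3ccccc3)cc(OCc3ccccc3)c2)cc1 | intermediate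
21 | 4-[(2S,3S)-3-(3,5-dihydroxyphenyl)-4-hydroxy-6-[2-(4-hydroxyphenyl)ethyl]-2,3-dihydro-1-benzofuran-2-yl]benzene-1,3-diol | Oc1ccc(CCc2cc(O)c3c(c2)O[C@H](c2ccc(O)cc2O)[C@H]3c2cc(O)cc(O)c2)cc1 | target

**Step count and risks**
Total: 9 steps. Longest linear sequence: 8 steps (1, 2, 3, 4, 6, 7, 8, 9); step 5 is a one-step branch.

Step 6 (Proposed new method). Three processes may fail: the ylide may discriminate the faces poorly, which lowers the enantiomeric purity at the carbon that becomes C3; the betaine may close through oxygen instead of carbon, which gives the regioisomeric dihydrofuran; and the sulfonium may undergo β-elimination. The fallback uses known chemistry, sets out from 9 and comes back at 17. Arbuzov reaction of 12 with triethyl phosphite gives diethyl {[3,5-bis(benzyloxy)phenyl]methyl}phosphonate F1. Horner–Wadsworth–Emmons olefination of 10 with F1 (t-BuOK, THF) gives 2,4-bis(benzyloxy)-1-{(E)-2-[3,5-bis(benzyloxy)phenyl]ethenyl}benzene F2. Mn(OAc)3-mediated oxidative [3+2] cycloaddition of 9 with F2 (AcOH, 70 °C) should add the dione radical to the alkene carbon remote from the 2,4-dioxygenated ring and close through oxygen on the oxidised benzylic position, giving the trans ketone as a racemate, that is 17 together with its (2R,3R) enantiomer F3. Preparative HPLC on a chiral stationary phase then gives 17, and the route continues with step 8.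

Step 4. A second conjugate addition of 9 to 11 (2:1 adduct) or retro-condensation on isolation may prevail. The fallback sets out from 9 and 10 and comes back at 11. A three-component Knoevenagel/thia-Michael reaction of 9, 10 and 4-methylbenzenethiol (cat. piperidine, CH2Cl2) traps the alkene as 2-{[2,4-bis(benzyloxy)phenyl][(4-methylphenyl)sulfanyl]methyl}-5-{2-[4-(benzyloxy)phenyl]ethyl}-3-hydroxycyclohex-2-en-1-one F4. Oxidation with mCPBA gives the storable sulfone 2-{[2,4-bis(benzyloxy)phenyl](4-methylbenzenesulfonyl)methyl}-5-{2-[4-(benzyloxy)phenyl]ethyl}-3-hydroxycyclohex-2-en-1-one F5. One equivalent of LiHMDS at −78 °C expels p-toluenesulfinate (E1cB) and releases 11 in the flask just before ylide 15 is added in step 6.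

Step 9. Over-reduction by hydrogenolysis of the benzylic C2–O bond of the dihydrofuran may compete with O-debenzylation and open the ring. The fallback sets out from 20 and comes back at 21 without hydrogen: BCl3 with pentamethylbenzene as cation scavenger, CH2Cl2, −78 °C, then methanol. No new compound is made (F0). Any re-ionisation at C2 under the Lewis acid should return to the trans isomer, since C3 is not affected.

**Further compounds**
F1 | step 6 | diethyl {[3,5-bis(benzyloxy)phenyl]methyl}phosphonate | CCOP(=O)(Cc1cc(OCc2ccccc2)cc(OCc2ccccc2)c1)OCC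
F2 | step 6 | 2,4-bis(benzyloxy)-1-{(E)-2-[3,5-bis(benzyloxy)phenyl]ethenyl}benzene | O(Cc1ccccc1)c1cc(OCc2ccccc2)ccc1/C=C/c1cc(OCc2ccccc2)cc(OCc2ccccc2)c1
F3 | step 6 | (2R,3R)-2-[2,4-bis(benzyloxy)phenyl]-3-[3,5-bis(benzyloxy)phenyl]-6-{2-[4-(benzyloxy)phenyl]ethyl}-3,5,6,7-tetrahydro-1-benzofuran-4(2H)-one | c1ccccc1COc1ccc(CCC2CC(=O)C3=C(C2)O[C@@H](c2ccc(OCc4ccccc4)cc2OCc2ccccc2)[C@@H]3c2cc(OCc3ccccc3)cc(OCc3ccccc3)c2)cc1
F4 | step 4 | 2-{[2,4-bis(benzyloxy)phenyl][(4-methylphenyl)sulfanyl]methyl}-5-{2-[4-(benzyloxy)phenyl]ethyl}-3-hydroxycyclohex-2-en-1-one | O=C1CC(CCc2ccc(OCc3ccccc3)cc2)CC(O)=C1C(Sc1ccc(C)cc1)c1ccc(OCc2ccccc2)cc1OCc1ccccc1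
F5 | step 4 | 2-{[2,4-bis(benzyloxy)phenyl](4-methylbenzenesulfonyl)methyl}-5-{2-[4-(benzyloxy)phenyl]ethyl}-3-hydroxycyclohex-2-en-1-one | O=C1CC(CCc2ccc(OCc3ccccc3)cc2)CC(O)=C1C(c1ccc(OCc2ccccc2)cc1OCc1ccccc1)S(=O)(=O)c1ccc(C)cc1
F0 | step 9 | none | none
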